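## Analysis of the target

The target (56) is a spiro[4.5]decane. Its cyclopentane (C1, C2, C3, C4, C5) carries a secondary carbinol at C5 and, at C1, a side arm that starts with C11 (bearing an exocyclic methylene) and continues as a conjugated triene, C12=C13 (E) and C14=C15 (Z), with C15 carrying CH2OH and a 4-methylpent-3-enyl group. Its cyclohexane (C4, C6, C7, C8, C9, C10) carries a 3-hydroxypropyl chain at C6, a tetrasubstituted exocyclic enal at C7 and a methyl carbinol at C10. There are five stereocentres (C1, quaternary spiro C4, C5, C6, C10). On the cyclopentane the C5–O bond and the C4–C10 bond are cis and the C1 arm is trans to both. On the cyclohexane C5, the C10 hydroxyl and the C6 chain share one face, while C3 and the C10 methyl lie on the other. The enal double bond has the CHO on the C6 side and the methyl on the C8 side; neither isomer is clearly favoured thermodynamically, so this geometry has to be enforced. Sensitive groups are the triene (acid, oxidants), the enal (γ-deprotonation, which would endanger both C6 and the geometry), and the tertiary C10 carbinol next to the quaternary C4 (ionisation and rearrangement). The hard points are the contiguous C5–C4–C10 array around a quaternary centre, the distinction between C6 and C8 as α-positions of a C7 ketone, and the enal geometry. The strategy rests on one feature: C5 bears oxygen cis to the C4–C10 bond and C10 is a carbinol carbon, so C5(OH)–C4–C10(=O) is a β-hydroxy ketone that a 2-isoxazoline spanning C4–C5, with C10 as its C=N carbon, stores in masked form.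

## Retrosynthetic reasoning

**Triene.** The C11–C12 bond of 56 is cut last, giving the enol triflate 48 and the dienylstannane 55. A stereospecific sp2–sp2 coupling brings in both alkene geometries ready-made, tolerates the free hydroxyls and the enal, and means the triene meets no further reagent.

**Functional-group level of the core.** 48 is traced to the enol triflate 43 without any skeletal change. The enal comes from the methyl ester, the hydroxypropyl chain from the C6 allyl group, and the C5 hydroxyl from its silyl ether. The ester is kept until C11 is finished because an enal would not survive that chemistry.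

**C11 and its methylene carbon.** 43 is cut at the C11–CH2 bond back to the ester 37, whose C1 arm is still the silyloxymethyl group. The methylene carbon is added to the C11 aldehyde as a methyl nucleophile and the resulting methyl ketone is enolised on the methyl side.

**Enoate geometry and the C6 chain.** 37 is traced to the bicyclic lactone 35, and 35 to the phosphonate ester 34 and the aldol product 30. The C7=C bond is cut as an intramolecular Horner–Wadsworth–Emmons olefination and the C6–C bond as an aldol addition to 28. Closing the tetrasubstituted alkene inside a six-membered lactone forces the carbonyl carbon cis to C6, which no intermolecular olefination of this ketone would do. The lactone oxygen sits on an allylic carbon, so it can afterwards be removed by hydrogenolysis through a π-allyl palladium intermediate, leaving exactly the allyl group needed for the chain.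

**Which α-carbon reacts.** 30 is traced through the enone 27 to the saturated ketone 26. Dehydrogenation can only occur towards C8–C9 because C6 adjoins the quaternary C4; in the enone C6 is the only enolisable carbon, so the C6/C8 problem disappears.

**C10 methyl.** 26 comes from the carbinol 25 by ketal hydrolysis, and 25 from the silylated ketol 24 by cutting the C10–CH3 bond. The methyl group must enter anti to O5; the silyl ether on O5, which sits over one face of the C10 carbonyl, is what enforces this.

**Ketol.** 24 and 23 are the β-hydroxy ketone revealed by N–O cleavage of the isoxazoline 21.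

**Key disconnection.** In 21 the C4–C10 and C5–O bonds are cut together. This opens the isoxazoline and the cyclohexane to the nitrile oxide 20, generated from the nitro ketal 19. The forward reaction builds the quaternary C4, the C5 oxygen and the six-membered ring at once, with C1 as the only controlling stereocentre.

**Tether.** 19 comes from the chloride 17 by halide-to-nitro exchange. 17 is cut at the C4–C6 bond into the enol triflate 10 and the alkylzinc 16, made from 15, 13, 11 and 14. Because C7 is already a ketal in the nucleophile, no β,γ-unsaturated ketone is ever formed and the C4=C5 alkene cannot migrate.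

**C1 stereocentre.** 10 is a regiodefined enol triflate. It is cut back to the enone 7, which comes from 6 and from 1 and 2. An asymmetric conjugate reduction sets C1 and delivers the enolate on the correct side in the same operation.

**Side chain.** 55 is cut at C12–C13/C13–C14 into the iodide 53 and the bis-stannane 54. 53 comes from 49 and 50 by carbometalation, which fixes the (Z) geometry through a chelate.

## Alternatives that were turned down

**Alternative 1:** The cyclopentane is disconnected at C4–C5 and C3–C4 back to a four-membered ketone on a terpene-derived cyclohexenone. In the forward step the lithiated sulfide A2 adds to the carbonyl of the enone A1, and acid then shifts a cyclopropane carbon to give the spiro cyclobutanone A3. In its favour, A1 is cheap and enantiopure, the C6 allyl group and all three carbons of the enal are present from the start, and the C10 methyl is in place; on these points it is stronger than the chosen route, which spends about six steps on the C6 chain and the enal. Against it, A3 lacks one ring carbon, so a regioselective one-carbon ring expansion is needed, followed by introduction of the C1 arm. The C5 and C10 oxygens are not set: C10 would need face-selective hydration of a trisubstituted alkene next to the quaternary centre, and C5 a selective ketone reduction. The isopropenyl group on C7 has to be moved into conjugation and one of its two methyls oxidised, which leaves the enal geometry open. The chosen route instead forms C4, C5 and the C10 carbonyl in one stereodefined event and has the C1 arm from the first stereocentre on.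

**Alternative 2:** The cyclohexane is disconnected at C4–C10 and C6–C7 into the furan A4 and the butenolide A5. Their intermolecular Diels–Alder reaction would give the oxa-bridged lactone A6 with C4, C6 and C10 set and the bridge oxygen destined to be the C10 hydroxyl. It is more convergent than the chosen route and sets three stereocentres in one step from simple pieces, against two in the chosen key step. Against it, furan cycloadditions are reversible, and this one pairs a 2,5-disubstituted furan with an α-alkylated dienophile whose α-carbon must become the quaternary C4. Regiochemistry and exo/endo preference rest only on weak biases. Afterwards the bridge must be opened towards C7 with formation of the tetrasubstituted alkene (geometry again uncontrolled), the cyclopentane is still to be closed, and C5 and C1 are still to be set. In the chosen route the cycloaddition is intramolecular and irreversible, the tether fixes its regiochemistry, and the oxygen is placed on C5.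

**Alternative 3:** Only the triene is disconnected: the C11 methylene and the C12=C13 bond arise from enyne cross-metathesis between the alkyne A7 and the diene A8 with a ruthenium carbene catalyst, giving the silyl ether A9. For the triene alone it is shorter and tin-free (the alkyne is one step from an aldehyde, where the chosen route needs three to reach the enol triflate), and on that point it is stronger. Against it, it says nothing about how the spirocyclic core and its five stereocentres are made, which is where the difficulty lies. The metathesis partner is a conjugated diene with a further trisubstituted alkene, so the carbene can enter at several positions, and the E selectivity at C12=C13 is not assured. The chosen route fixes that geometry by a stereospecific coupling and addresses the core.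

Key step: step 8

Remarks on the chemistry: locants C1–C15 are those defined in the analysis, not systematic locants. The carbinol carbon created in step 14 is carried as a mixture of epimers because step 18 removes it. The ligand enantiomer in step 3 is assumed by analogy with 3-alkylcyclopentenones; the other enantiomer is used if the first run shows the opposite sense.

## Route

Step 1
Reactants: 1 3-ethoxycyclopent-2-en-1-one; 2 (chloromethyl)(isopropoxy)dimethylsilane
Product: 6 3-(hydroxymethyl)cyclopent-2-en-1-one, via Grignard reagent 3 (not isolated), via silylmethyl carbinol 4 (not isolated), via enol ether diol 5 (not isolated)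
Conditions: 2, Mg, THF, 40 °C; 1 added at 0 °C; then KF, KHCO3, 30% H2O2, THF/MeOH, rt; then 1 M HCl, rt
Reagents that add atoms: hydrogen peroxide (OO); water (O)
Why: Stork–Danheiser sequence with a silicon-based hydroxymethyl anion equivalent: the Grignard reagent adds 1,2 to the vinylogous ester, Tamao oxidation turns C–Si into C–OH, and acid hydrolysis with loss of the tertiary hydroxyl transposes the enone so that the new carbon sits on the β-position.

Step 2
Reactants: 6 3-(hydroxymethyl)cyclopent-2-en-1-one
Product: 7 3-{[(tert-butyldimethylsilyl)oxy]methyl}cyclopent-2-en-1-one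
Conditions: TBSCl, imidazole, DMF, 0 °C → rt
Reagents that add atoms: tert-butyldimethylsilyl chloride (CC(C)(C)[Si](C)(C)Cl)
Why: Standard silylation of a primary alcohol; this ether is the C11 protecting group carried through the key step up to step 19.

Step 3
Reactants: 7 3-{[(tert-butyldimethylsilyl)oxy]methyl}cyclopent-2-en-1-one
Product: 10 (3R)-3-{[(tert-butyldimethylsilyl)oxy]methyl}cyclopent-1-en-1-yl trifluoromethanesulfonate, via bis(enol) silane 8 (not isolated), via lithium enolate 9 (not isolated)
Conditions: CuCl (5 mol%), NaOtBu (5 mol%), (R)-p-tol-BINAP (5 mol%), Ph2SiH2 (0.55 equiv), toluene, 0 °C; then MeLi, THF, 0 °C; then PhNTf2, −78 °C → rt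
Reagents that add atoms: N-phenylbis(trifluoromethanesulfonimide) (O=S(=O)(N(c1ccccc1)S(=O)(=O)C(F)(F)F)C(F)(F)F)
Why: Copper hydride-catalysed asymmetric conjugate reduction of a β-substituted cyclopentenone sets C1 by enantioface-selective hydride delivery and stores the regiodefined enolate as a silyl enol ether; silicon-to-lithium exchange and O-triflation then fix the double bond between the future C4 and C5.

Step 4
Reactants: 11 4-chlorobutanoyl chloride
Product: 13 1-bromo-5-chloropentan-2-one, via diazoketone 12 (not isolated)
Conditions: CH2N2 (2.2 equiv), Et2O, 0 °C; then 48% aq HBr, 0 °C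
Reagents that add atoms: diazomethane (C=[N+]=[N-]); hydrogen bromide (Br)
Why: Acylation of diazomethane gives the diazoketone and HBr converts it into the bromomethyl ketone (Nierenstein reaction), which places the bromine unambiguously on the future C6.

Step 5
Reactants: 13 1-bromo-5-chloropentan-2-one; 14 ethane-1,2-diol
Product: 15 2-(bromomethyl)-2-(3-chloropropyl)-1,3-dioxolane
Conditions: TsOH·H2O (cat.), benzene, Dean–Stark, reflux
Reagents that add atoms: none
Why: Acid-catalysed ketalisation with azeotropic removal of water; the C7 carbonyl is masked before any organometallic step.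

Step 6
Reactants: 15 2-(bromomethyl)-2-(3-chloropropyl)-1,3-dioxolane; 10 (3R)-3-{[(tert-butyldimethylsilyl)oxy]methyl}cyclopent-1-en-1-yl trifluoromethanesulfonate
Product: 17 tert-butyl{[(1R)-3-{[2-(3-chloropropyl)-1,3-dioxolan-2-yl]methyl}cyclopent-2-en-1-yl]methoxy}dimethylsilane, via alkylzinc bromide 16 (not isolated)
Conditions: Zn dust, LiCl, THF, 50 °C; then 10, Pd2(dba)3 (2.5 mol%), SPhos (10 mol%), THF/NMP, 60 °C
Reagents that add atoms: none
Why: Zinc inserts into the C–Br bond only (the alkyl chloride is inert) and the resulting alkylzinc, which has no β-hydrogen, undergoes Negishi sp2–sp3 coupling with the enol triflate; with C7 already a ketal the alkene cannot leave the C4=C5 position.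

Step 7
Reactants: 17 tert-butyl{[(1R)-3-{[2-(3-chloropropyl)-1,3-dioxolan-2-yl]methyl}cyclopent-2-en-1-yl]methoxy}dimethylsilane
Product: 19 tert-butyldimethyl{[(1R)-3-{[2-(3-nitropropyl)-1,3-dioxolan-2-yl]methyl}cyclopent-2-en-1-yl]methoxy}silane, via iodide 18 (not isolated)
Conditions: NaI, DMF, 60 °C; then NaNO2, phloroglucinol, rt
Reagents that add atoms: sodium nitrite ([Na+].[O-]N=O)
Why: Finkelstein exchange followed by Kornblum displacement with nitrite gives the primary nitroalkane; phloroglucinol traps nitrite ester so that the product is not nitrosated.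

Step 8
Reactants: 19 tert-butyldimethyl{[(1R)-3-{[2-(3-nitropropyl)-1,3-dioxolan-2-yl]methyl}cyclopent-2-en-1-yl]methoxy}silane
Product: 21 spiro-fused isoxazoline (ring C10=N–O–C5 across C4–C5; C7 dioxolane; C1 CH2OTBS), via nitrile oxide 20 (not isolated)
Conditions: PhNCO (3 equiv), Et3N (0.2 equiv), benzene (0.01 M), slow addition, 25 → 60 °C
Reagents that add atoms: none
Why: Phenyl isocyanate with catalytic Et3N dehydrates the primary nitro group to nitrile oxide 20 (Mukaiyama–Hoshino dehydration), which undergoes a concerted, suprafacial [3+2] cycloaddition with the trisubstituted alkene of the same molecule. The closest known reaction type is the intramolecular nitrile oxide–alkene cycloaddition of ω-nitroalkenes, whose isoxazolines are later opened reductively to β-hydroxy ketones. The cyclohexane closes in the exo mode: the dipole carbon C10 bonds to the proximal, fully substituted alkene carbon C4 through the five-atom tether (ring C4, C6, C7, C8, C9, C10), helped by the geminal substitution at the C7 ketal, and the isoxazoline closes in the same event by O–C5 bond formation (ring C10, N, O, C5, C4). Regiochemistry is fixed by the tether, because the reverse orientation would require a bridged seven-membered carbocycle. C4 and C5 are attacked on the same face, so the C4–C10 and C5–O bonds are necessarily cis; the face is chosen by the C1 stereocentre, whose CH2OTBS group is allylic to C5 and shields its own side, so the dipole adds anti and both new bonds end up trans to the C1 arm. The step needs this facial selectivity and must outrun dimerisation of 20 to the furoxan, which high dilution and slow generation of the dipole are meant to secure.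

Step 9
Reactants: 21 spiro-fused isoxazoline
Product: 23 ketol (C5–OH; C10 ketone; C7 dioxolane; C1 CH2OTBS), via hydroxy imine 22 (not isolated)
Conditions: H2 (1 atm), Raney nickel, B(OH)3, MeOH/H2O 5:1, rt
Reagents that add atoms: water (O)
Why: Hydrogenolysis of the N–O bond and hydrolysis of the resulting β-hydroxy imine under boric acid buffering unmask the ketol; no epimerisable centre is present and ketal and silyl ether are untouched.

Step 10
Reactants: 23 ketol
Product: 24 C5 tert-butyldimethylsilyl ether of ketol 23
Conditions: TBSOTf, 2,6-lutidine, CH2Cl2, −78 → 0 °C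
Reagents that add atoms: tert-butyldimethylsilyl trifluoromethanesulfonate (CC(C)(C)[Si](C)(C)OS(=O)(=O)C(F)(F)F)
Why: Silylation of the hindered secondary alcohol with the silyl triflate; the bulky ether prevents chelation and retro-aldol cleavage and shields the face of the C10 carbonyl over which O5 lies.

Step 11
Reactants: 24 C5 silyl ether of the ketol
Product: 25 C10 methyl carbinol (C10–OH cis to C5 on the cyclohexane; C7 dioxolane)
Conditions: MeMgBr, CeCl3, THF, −78 → 0 °C
Reagents that add atoms: methylmagnesium bromide (C[Mg]Br)
Why: Organocerium-type 1,2-addition to a hindered, enolisable ketone; O5 is cis to C10 on the cyclopentane, so its silyl group covers one face of the carbonyl, the methyl enters from the C3 side, and the new hydroxyl ends up on the C5 side as in the target.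

Step 12
Reactants: 25 C10 methyl carbinol
Product: 26 C7 ketone (C10 tertiary alcohol; C5 OTBS; C1 CH2OTBS)
Conditions: pyridinium tosylate (cat.), acetone/H2O 10:1, 50 °C
Reagents that add atoms: water (O)
Why: Mild acid-catalysed ketal hydrolysis that spares both silyl ethers and the tertiary alcohol.

Step 13
Reactants: 26 C7 ketone
Product: 27 C8=C9 enone
Conditions: IBX, DMSO, 70 °C
Reagents that add atoms: none
Why: IBX dehydrogenation of a ketone to its enone; only the C8–C9 side can be desaturated because C6 adjoins the quaternary C4, and this leaves C6 as the only enolisable position.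

Step 14
Reactants: 27 C8=C9 enone; 28 prop-2-enal
Product: 30 C6 aldol adduct (C6–CH(OH)–CH=CH2; chain cis to C5), via lithium dienolate 29 (not isolated)
Conditions: LiN(iPr)2 (2.2 equiv), THF, −78 °C; 28, −78 °C; AcOH quench at −78 °C
Reagents that add atoms: none
Why: Kinetic α′-deprotonation gives the cross-conjugated dienolate whose only nucleophilic carbon is C6, and aldol addition to acrolein occurs 1,2 at low temperature; attack is expected axially on the half-chair with C5 pseudoequatorial, anti to the C4–C3 bond and on the face of the C10 alkoxide and not of the C10 methyl, which places the new chain cis to C5.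

Step 15
Reactants: 30 C6 aldol adduct
Product: 32 saturated β-hydroxy ketone, via silyl enol ether 31 (not isolated)
Conditions: [(Ph3P)CuH]6 (5 mol%), PhSiH3 (1.5 equiv), toluene, rt; then aq NH4F
Reagents that add atoms: none
Why: Copper hydride-catalysed conjugate reduction is selective for the enone over the isolated vinyl group and forms the enolate on the C8 side, so C6 is not touched.

Step 16
Reactants: 32 saturated β-hydroxy ketone; 33 2-(diethoxyphosphoryl)propanoic acid
Product: 34 phosphonate ester of the aldol hydroxyl
Conditions: DCC, DMAP (cat.), CH2Cl2, 0 °C → rt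
Reagents that add atoms: none
Why: Steglich esterification of the secondary allylic alcohol; the tertiary C10 alcohol does not compete and the mild conditions avoid retro-aldol cleavage.

Step 17
Reactants: 34 phosphonate ester
Product: 35 bicyclic unsaturated δ-lactone (ring O–CH(vinyl)–C6–C7=C(CH3)–C(=O))
Conditions: LiCl, DBU, MeCN, rt
Reagents that add atoms: none
Why: Intramolecular Horner–Wadsworth–Emmons olefination with LiCl/amine base is the standard way from β-hydroxy ketones to 5,6-dihydropyran-2-ones; because the new tetrasubstituted C7=C bond lies in a six-membered ring, the carbonyl carbon is forced cis to C6, which is the enal geometry of the target.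

Step 18
Reactants: 35 bicyclic unsaturated δ-lactone
Product: 37 methyl (Z)-enoate with C6 allyl group, via enoic acid 36 (not isolated)
Conditions: Pd2(dba)3 (2.5 mol%), PBu3 (10 mol%), HCO2H, Et3N, THF, 40 °C; then TMSCHN2, MeOH/toluene, 0 °C
Reagents that add atoms: (trimethylsilyl)diazomethane (C[Si](C)(C)C=[N+]=[N-])
Why: Zerovalent palladium ionises the allylic C–O bond of the vinyl lactone to a π-allyl carboxylate and formate delivers hydride to the more substituted allyl terminus (Tsuji formate reduction, favoured by PBu3), leaving a terminal allyl group on C6 and the enoic acid, which is esterified; the C7=C bond is not involved and keeps the geometry the ring imposed.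

Step 19
Reactants: 37 methyl (Z)-enoate with C6 allyl group
Product: 38 C11 primary alcohol
Conditions: HF·pyridine, pyridine, THF, 0 °C
Reagents that add atoms: none
Why: Buffered HF·pyridine cleaves the primary silyl ether much faster than the hindered secondary one at C5.

Step 20
Reactants: 38 C11 primary alcohol
Product: 39 C11 aldehyde
Conditions: Dess–Martin periodinane, NaHCO3, CH2Cl2, 0 °C → rt
Reagents that add atoms: none
Why: Buffered Dess–Martin oxidation; C1 stays in the more stable arrangement trans to the C5 silyloxy group.

Step 21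
Reactants: 39 C11 aldehyde
Product: 40 C11 secondary alcohol (1-hydroxyethyl on C1; epimers at C11)
Conditions: MeMgBr (2.2 equiv), THF, −78 °C
Reagents that add atoms: methylmagnesium bromide (C[Mg]Br)
Why: Grignard addition to the aldehyde at low temperature; the hindered tetrasubstituted enoate does not react and the new carbinol centre is oxidised away in the next step.

Step 22
Reactants: 40 C11 secondary alcohol
Product: 41 C11 methyl ketone
Conditions: Dess–Martin periodinane, NaHCO3, CH2Cl2, rt
Reagents that add atoms: none
Why: Dess–Martin oxidation of the secondary alcohol; the tertiary alcohol and the silyl ether are inert.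

Step 23
Reactants: 41 C11 methyl ketone
Product: 43 C11 enol triflate (C1–C(OTf)=CH2), via potassium enolate 42 (not isolated)
Conditions: KN(SiMe3)2 (2.1 equiv), THF, −78 °C; PhNTf2, −78 → 0 °C
Reagents that add atoms: N-phenylbis(trifluoromethanesulfonimide) (O=S(=O)(N(c1ccccc1)S(=O)(=O)C(F)(F)F)C(F)(F)F)
Why: After the first equivalent of base is consumed by the tertiary alcohol, kinetic deprotonation of the methyl ketone on the unhindered methyl side and O-triflation give the 1,1-disubstituted enol triflate that carries C11 and its methylene carbon.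

Step 24
Reactants: 43 C11 enol triflate
Product: 45 C6 3-hydroxypropyl compound, via alkylborane 44 (not isolated)
Conditions: 9-BBN, THF, 0 °C → rt; then 30% H2O2, pH 7 buffer
Reagents that add atoms: hydrogen peroxide (OO)
Why: 9-BBN hydroborates the monosubstituted terminal alkene anti-Markovnikov while the electron-poor enol triflate and the tetrasubstituted enoate are inert; buffered peroxide oxidation spares ester and triflate.

Step 25
Reactants: 45 C6 3-hydroxypropyl compound
Product: 46 allylic alcohol (C7=C(CH3)–CH2OH)
Conditions: iBu2AlH (5 equiv), CH2Cl2, −78 → −40 °C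
Reagents that add atoms: none
Why: iBu2AlH reduces the α,β-unsaturated ester 1,2 to the allylic alcohol at low temperature without touching the enol triflate.

Step 26
Reactants: 46 allylic alcohol
Product: 47 enal (C7=C(CH3)–CHO; CHO on the C6 side)
Conditions: MnO2 (excess), CH2Cl2, rt
Reagents that add atoms: none
Why: MnO2 oxidises only the allylic primary alcohol; the saturated primary and tertiary alcohols stay and the alkene geometry is kept.

Step 27
Reactants: 47 enal
Product: 48 C5-desilylated enal enol triflate
Conditions: HF·pyridine, THF, rt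
Reagents that add atoms: none
Why: Acidic fluoride removes the remaining hindered secondary silyl ether; enal, enol triflate and tertiary alcohol are stable to it.

Step 28
Reactants: 49 5-bromo-2-methylpent-2-ene; 50 prop-2-yn-1-ol
Product: 53 (2Z)-3-iodo-2-(4-methylpent-3-en-1-yl)prop-2-en-1-ol, via Grignard reagent 51 (not isolated), via alkenylmagnesium chelate 52 (not isolated)
Conditions: 49, Mg, Et2O; 50, CuI (10 mol%), Et2O/THF, 0 °C → rt; then I2, −20 °C
Reagents that add atoms: iodine (II)
Why: Copper-catalysed anti-carbomagnesiation of propargyl alcohol places the alkyl group on C2 and magnesium on C3 in a five-membered alkoxide chelate, and iodinolysis with retention gives the iodoalkene with iodine cis to CH2OH.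

Step 29
Reactants: 53 (2Z)-3-iodo-2-(4-methylpent-3-en-1-yl)prop-2-en-1-ol; 54 (E)-1,2-bis(tributylstannyl)ethene
Product: 55 (2Z,4E)-2-(4-methylpent-3-en-1-yl)-5-(tributylstannyl)penta-2,4-dien-1-ol
Conditions: 54 (2.5 equiv), PdCl2(MeCN)2 (5 mol%), DMF, rt
Reagents that add atoms: none
Why: Stille coupling of the vinyl iodide with an excess of the bis-stannane occurs once, with retention at both partners.

Step 30
Reactants: 48 C5-desilylated enal enol triflate; 55 (2Z,4E)-2-(4-methylpent-3-en-1-yl)-5-(tributylstannyl)penta-2,4-dien-1-ol
Product: 56 target CNP0249558.1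
Conditions: Pd(PPh3)4 (10 mol%), CuCl, LiCl, DMSO, 25 → 50 °C
Reagents that add atoms: none
Why: Stille coupling of a hindered 1-substituted vinyl triflate under CuCl/LiCl promotion joins C11 to C12 with retention of the (E) geometry; free hydroxyls and the enal are tolerated, so the triene is made last.

## Compound list

1 | 3-ethoxycyclopent-2-en-1-one | CCOC1=CC(=O)CC1 | starting material
2 | (chloromethyl)(isopropoxy)dimethylsilane | CC(C)O[Si](C)(C)CCl | starting material
3 | {[isopropoxy(dimethyl)silyl]methyl}magnesium chloride | CC(C)O[Si](C)(C)C[Mg]Cl | intermediate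
4 | 3-ethoxy-1-{[isopropoxy(dimethyl)silyl]methyl}cyclopent-2-en-1-ol (formed as its magnesium alkoxide) | CCOC1=CC(O)(C[Si](C)(C)OC(C)C)CC1 | intermediate
5 | 3-ethoxy-1-(hydroxymethyl)cyclopent-2-en-1-ol | CCOC1=CC(O)(CO)CC1 | intermediate
6 | 3-(hydroxymethyl)cyclopent-2-en-1-one | O=C1C=C(CO)CC1 | intermediate
7 | 3-{[(tert-butyldimethylsilyl)oxy]methyl}cyclopent-2-en-1-one | O=C1C=C(CO[Si](C)(C)C(C)(C)C)CC1 | intermediate
8 | bis{[(3R)-3-{[(tert-butyldimethylsilyl)oxy]methyl}cyclopent-1-en-1-yl]oxy}diphenylsilane | c1ccccc1[Si](c1ccccc1)(OC1=C[C@H](CO[Si](C)(C)C(C)(C)C)CC1)OC1=C[C@H](CO[Si](C)(C)C(C)(C)C)CC1 | intermediate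
9 | lithium (3R)-3-{[(tert-butyldimethylsilyl)oxy]methyl}cyclopent-1-en-1-olate | [Li]OC1=C[C@H](CO[Si](C)(C)C(C)(C)C)CC1 | intermediate
10 | (3R)-3-{[(tert-butyldimethylsilyl)oxy]methyl}cyclopent-1-en-1-yl trifluoromethanesulfonate | O=S(=O)(OC1=C[C@H](CO[Si](C)(C)C(C)(C)C)CC1)C(F)(F)F | intermediate
11 | 4-chlorobutanoyl chloride | ClCCCC(Cl)=O | starting material
12 | 5-chloro-1-diazopentan-2-one | ClCCCC(=O)C=[N+]=[N-] | intermediate
13 | 1-bromo-5-chloropentan-2-one | ClCCCC(=O)CBr | intermediate
14 | ethane-1,2-diol | OCCO | starting material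
15 | 2-(bromomethyl)-2-(3-chloropropyl)-1,3-dioxolane | ClCCCC1(CBr)OCCO1 | intermediate
16 | {[2-(3-chloropropyl)-1,3-dioxolan-2-yl]methyl}zinc bromide | ClCCCC1(C[Zn]Br)OCCO1 | intermediate
17 | tert-butyl{[(1R)-3-{[2-(3-chloropropyl)-1,3-dioxolan-2-yl]methyl}cyclopent-2-en-1-yl]methoxy}dimethylsilane | ClCCCC1(OCCO1)CC2=C[C@H](CO[Si](C)(C)C(C)(C)C)CC2 | intermediate
18 | tert-butyl{[(1R)-3-{[2-(3-iodopropyl)-1,3-dioxolan-2-yl]methyl}cyclopent-2-en-1-yl]methoxy}dimethylsilane | ICCCC1(OCCO1)CC2=C[C@H](CO[Si](C)(C)C(C)(C)C)CC2 | intermediate
19 | tert-butyldimethyl{[(1R)-3-{[2-(3-nitropropyl)-1,3-dioxolan-2-yl]methyl}cyclopent-2-en-1-yl]methoxy}silane (substrate of the key step) | [O-][N+](=O)CCCC1(OCCO1)CC2=C[C@H](CO[Si](C)(C)C(C)(C)C)CC2 | intermediate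
20 | nitrile oxide from 19 (C10≡N–O) | [O-][N+]#CCCC1(OCCO1)CC2=C[C@H](CO[Si](C)(C)C(C)(C)C)CC2 | intermediate
21 | spiro-fused 2-isoxazoline: ring C10=N–O–C5 fused across C4–C5, cyclohexane C4, C6–C10 spiro at C4, C7 as 1,3-dioxolane, C1 CH2OTBS; O5 and C10 cis, both trans to the C1 arm (product of the key step) | CC(C)(C)[Si](C)(C)OC[C@@H]1CC[C@]2(CC3(OCCO3)CCC2=NO4)[C@H]14 | intermediate
22 | β-hydroxy imine (C5–OH, C10=NH), otherwise as 21 | CC(C)(C)[Si](C)(C)OC[C@@H]1CC[C@]2(CC3(OCCO3)CCC2=N)[C@H]1O | intermediate
23 | ketol: C5–OH cis to C10 ketone, C7 dioxolane, C1 CH2OTBS trans to O5 | CC(C)(C)[Si](C)(C)OC[C@@H]1CC[C@]2(CC3(OCCO3)CCC2=O)[C@H]1O | intermediate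
24 | C5 tert-butyldimethylsilyl ether of 23 | CC(C)(C)[Si](C)(C)OC[C@@H]1CC[C@]2(CC3(OCCO3)CCC2=O)[C@H]1O[Si](C)(C)C(C)(C)C | intermediate
25 | C10 methyl carbinol: C10–OH on the same cyclohexane face as C5, methyl on the C3 face; C7 dioxolane; C5 OTBS; C1 CH2OTBS | CC(C)(C)[Si](C)(C)OC[C@@H]1CC[C@]2(CC3(OCCO3)CC[C@]2(C)O)[C@H]1O[Si](C)(C)C(C)(C)C | intermediate
26 | C7 ketone of 25 | CC(C)(C)[Si](C)(C)OC[C@@H]1CC[C@]2(CC(=O)CC[C@]2(C)O)[C@H]1O[Si](C)(C)C(C)(C)C | intermediate
27 | C8=C9 enone (C7 ketone, C10 tertiary allylic alcohol) | CC(C)(C)[Si](C)(C)OC[C@@H]1CC[C@]2(CC(=O)C=C[C@]2(C)O)[C@H]1O[Si](C)(C)C(C)(C)C | intermediate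
28 | prop-2-enal | C=CC=O | starting material
29 | dilithium dienolate/alkoxide of 27 (C6=C7–OLi, C10–OLi) | CC(C)(C)[Si](C)(C)OC[C@@H]1CC[C@]2(C=C(O[Li])C=C[C@]2(C)O[Li])[C@H]1O[Si](C)(C)C(C)(C)C | intermediate
30 | aldol adduct: C6 bears CH(OH)–CH=CH2 on the C5 face (carbinol epimers), C8=C9 enone | CC(C)(C)[Si](C)(C)OC[C@@H]1CC[C@]2([C@H](C(O)C=C)C(=O)C=C[C@]2(C)O)[C@H]1O[Si](C)(C)C(C)(C)C | intermediate
31 | phenylsilyl enol ether (C7=C8) of 32 | CC(C)(C)[Si](C)(C)OC[C@@H]1CC[C@]2([C@H](C(O)C=C)C(O[SiH2]c3ccccc3)=CC[C@]2(C)O)[C@H]1O[Si](C)(C)C(C)(C)C | intermediate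
32 | saturated β-hydroxy ketone (C7 ketone, C6 CH(OH)–CH=CH2) | CC(C)(C)[Si](C)(C)OC[C@@H]1CC[C@]2([C@H](C(O)C=C)C(=O)CC[C@]2(C)O)[C@H]1O[Si](C)(C)C(C)(C)C | intermediate
33 | 2-(diethoxyphosphoryl)propanoic acid | CCOP(=O)(OCC)C(C)C(=O)O | starting material
34 | 2-(diethoxyphosphoryl)propanoate ester of the aldol hydroxyl of 32 | CC(C)(C)[Si](C)(C)OC[C@@H]1CC[C@]2([C@H](C(OC(=O)C(C)P(=O)(OCC)OCC)C=C)C(=O)CC[C@]2(C)O)[C@H]1O[Si](C)(C)C(C)(C)C | intermediate
35 | bicyclic unsaturated δ-lactone: ring O–CH(vinyl)–C6–C7=C(CH3)–C(=O), fused to the cyclohexane at C6–C7 | CC(C)(C)[Si](C)(C)OC[C@@H]1CC[C@]2([C@@H]3C(C=C)OC(=O)C(C)=C3CC[C@]2(C)O)[C@H]1O[Si](C)(C)C(C)(C)C | intermediate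
36 | enoic acid: C7=C(CH3)–CO2H with CO2H on the C6 side; C6 allyl | CC(C)(C)[Si](C)(C)OC[C@@H]1CC[C@]2([C@H](CC=C)/C(=C(/C)C(=O)O)CC[C@]2(C)O)[C@H]1O[Si](C)(C)C(C)(C)C | intermediate
37 | methyl ester of 36 | CC(C)(C)[Si](C)(C)OC[C@@H]1CC[C@]2([C@H](CC=C)/C(=C(/C)C(=O)OC)CC[C@]2(C)O)[C@H]1O[Si](C)(C)C(C)(C)C | intermediate
38 | C11 primary alcohol (C1 CH2OH; C5 OTBS) | OC[C@@H]1CC[C@]2([C@H](CC=C)/C(=C(/C)C(=O)OC)CC[C@]2(C)O)[C@H]1O[Si](C)(C)C(C)(C)C | intermediate
39 | C11 aldehyde (C1 CHO) | O=C[C@@H]1CC[C@]2([C@H](CC=C)/C(=C(/C)C(=O)OC)CC[C@]2(C)O)[C@H]1O[Si](C)(C)C(C)(C)C | intermediate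
40 | C11 secondary alcohol (C1 CH(OH)CH3, epimers) | CC(O)[C@@H]1CC[C@]2([C@H](CC=C)/C(=C(/C)C(=O)OC)CC[C@]2(C)O)[C@H]1O[Si](C)(C)C(C)(C)C | intermediate
41 | C11 methyl ketone (C1 acetyl) | CC(=O)[C@@H]1CC[C@]2([C@H](CC=C)/C(=C(/C)C(=O)OC)CC[C@]2(C)O)[C@H]1O[Si](C)(C)C(C)(C)C | intermediate
42 | dipotassium enolate/alkoxide of 41 | C=C(O[K])[C@@H]1CC[C@]2([C@H](CC=C)/C(=C(/C)C(=O)OC)CC[C@]2(C)O[K])[C@H]1O[Si](C)(C)C(C)(C)C | intermediate
43 | C11 enol triflate (C1–C(OTf)=CH2), C6 allyl, methyl enoate, C5 OTBS | C=C(OS(=O)(=O)C(F)(F)F)[C@@H]1CC[C@]2([C@H](CC=C)/C(=C(/C)C(=O)OC)CC[C@]2(C)O)[C@H]1O[Si](C)(C)C(C)(C)C | intermediate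
44 | B-alkyl-9-borabicyclo[3.3.1]nonane from 43 | C=C(OS(=O)(=O)C(F)(F)F)[C@@H]1CC[C@]2([C@H](CCCB3C4CCCC3CCC4)/C(=C(/C)C(=O)OC)CC[C@]2(C)O)[C@H]1O[Si](C)(C)C(C)(C)C | intermediate
45 | C6 3-hydroxypropyl compound (methyl enoate, enol triflate, C5 OTBS) | C=C(OS(=O)(=O)C(F)(F)F)[C@@H]1CC[C@]2([C@H](CCCO)/C(=C(/C)C(=O)OC)CC[C@]2(C)O)[C@H]1O[Si](C)(C)C(C)(C)C | intermediate
46 | allylic alcohol (C7=C(CH3)–CH2OH) | C=C(OS(=O)(=O)C(F)(F)F)[C@@H]1CC[C@]2([C@H](CCCO)/C(=C(/C)CO)CC[C@]2(C)O)[C@H]1O[Si](C)(C)C(C)(C)C | intermediate
47 | enal with C5 OTBS | C=C(OS(=O)(=O)C(F)(F)F)[C@@H]1CC[C@]2([C@H](CCCO)/C(=C(/C)C=O)CC[C@]2(C)O)[C@H]1O[Si](C)(C)C(C)(C)C | intermediate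
48 | fully deprotected core as its C11 enol triflate | C=C(OS(=O)(=O)C(F)(F)F)[C@@H]1CC[C@]2([C@H](CCCO)/C(=C(/C)C=O)CC[C@]2(C)O)[C@H]1O | intermediate
49 | 5-bromo-2-methylpent-2-ene | CC(C)=CCCBr | starting material
50 | prop-2-yn-1-ol | C#CCO | starting material
51 | (4-methylpent-3-en-1-yl)magnesium bromide | CC(C)=CCC[Mg]Br | intermediate
52 | (Z)-alkenylmagnesium alkoxide chelate from carbomagnesiation | Br[Mg]OC/C(CCC=C(C)C)=C\[Mg]Br | intermediate
53 | (2Z)-3-iodo-2-(4-methylpent-3-en-1-yl)prop-2-en-1-ol | OC/C(CCC=C(C)C)=C\I | intermediate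
54 | (E)-1,2-bis(tributylstannyl)ethene | CCCC[Sn](CCCC)(CCCC)/C=C/[Sn](CCCC)(CCCC)CCCC | starting material
55 | (2Z,4E)-2-(4-methylpent-3-en-1-yl)-5-(tributylstannyl)penta-2,4-dien-1-ol | OC/C(CCC=C(C)C)=C\C=C\[Sn](CCCC)(CCCC)CCCC | intermediate
56 | CNP0249558.1 | C=C(/C=C/C=C(\CO)CCC=C(C)C)[C@@H]1CC[C@]2([C@H](CCCO)/C(=C(/C)C=O)CC[C@]2(C)O)[C@H]1O | target

## Step count and least certain steps

Total: 30 steps. Longest linear sequence: 26 steps (steps 1–3, 6–27 and 30). Steps 4–5 and 28–29 make the two side fragments.

**Step 8 (key step).** The dipole carbon has to bond to a fully substituted alkene carbon, so cyclisation may be slow enough for the nitrile oxide to dimerise to the furoxan. Facial selectivity may also be incomplete, since the only control is a CH2OTBS group allylic to C5. Fallback: the silyl nitronate variant of the same bond construction. Setting out from 19, TMSCl/Et3N gives the trimethylsilyl nitronate F1, a dipole that does not dimerise and can be heated. Its intramolecular cycloaddition gives the N-silyloxy isoxazolidine F2, and acid-induced loss of trimethylsilanol returns to the route at 21.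

**Step 14.** The chain may enter C6 with poor facial selectivity, because the two flanks of C6 differ only through the more remote C10 methyl/oxygen pair. The aldol may also revert, or acrolein may react 1,4. Fallback: form the C–C bond by alkylation and add the oxygen afterwards. Setting out from 27, α′-alkylation of the dienolate with allyl bromide gives the C6-allyl enone F3. If it forms as the wrong C6 epimer, re-enolisation and kinetic protonation from the same preferred face corrects it. Allylic hydroxylation of the terminal allyl group with SeO2 (cat.)/tBuOOH then rejoins the route at 30.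

**Step 18.** Hydride may be delivered to the terminal allyl carbon, giving the internal propenyl isomer, or the π-allyl intermediate may lose the C6 hydrogen to give a diene, or be captured by the nearby C10 hydroxyl. Fallback: avoid the allylic oxygen altogether. Setting out from 27 through the allyl enone F3, copper hydride reduction gives the C6-allyl ketone F4. Intermolecular Horner–Wadsworth–Emmons olefination with methyl 2-(dimethoxyphosphoryl)propanoate (NaH, DME, reflux) then gives 37, where the route is rejoined. It forms together with its geometric isomer F5, which has to be separated because the ring template is lost.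

**Step 11.** The methyl group may add from the O5 face (for example if the silyl ether is lost and the magnesium alkoxide chelates), or the hindered ketone may simply enolise. Fallback: deliver the oxygen rather than the carbon. Setting out from 23, Peterson methylenation (Me3SiCH2Li/CeCl3 to the β-hydroxysilane F6, then KH) gives the exocyclic alkene F7. Hydroxyl-directed epoxidation with VO(acac)2/tBuOOH places the oxygen on the O5 face to give epoxide F8, and LiAlH4 opens it at the CH2 terminus to the diol F9. Selective silylation of the secondary hydroxyl (TBSOTf, −78 °C) rejoins the route at 25.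

**Step 3.** Enantioselectivity may be insufficient with the silyloxymethyl substituent, or the regiodefined enolate may equilibrate during the silicon-to-lithium exchange. Fallback: set C1 by conjugate addition instead of conjugate reduction. Setting out from the Grignard reagent 3, CuBr·SMe2 with a chiral ferrocenyl diphosphine catalyses its asymmetric addition to cyclopent-2-en-1-one F10. Trapping the magnesium enolate with PhNTf2 gives the enol triflate F11, Negishi coupling with 16 gives F12, Tamao oxidation gives the alcohol F13, and silylation with TBSCl rejoins the route at 17.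

## Further compounds

F1 | step 8 | trimethylsilyl nitronate of 19 | C[Si](C)(C)O[N+]([O-])=CCCC1(OCCO1)CC2=C[C@H](CO[Si](C)(C)C(C)(C)C)CC2
F2 | step 8 | N-(trimethylsilyloxy)isoxazolidine cycloadduct (C10 epimers) | CC(C)(C)[Si](C)(C)OC[C@@H]1CC[C@]2(CC3(OCCO3)CCC2N(O[Si](C)(C)C)O4)[C@H]14
F3 | step 14 | C6-allyl C8=C9 enone | CC(C)(C)[Si](C)(C)OC[C@@H]1CC[C@]2([C@H](CC=C)C(=O)C=C[C@]2(C)O)[C@H]1O[Si](C)(C)C(C)(C)C
F4 | step 18 | C6-allyl C7 ketone | CC(C)(C)[Si](C)(C)OC[C@@H]1CC[C@]2([C@H](CC=C)C(=O)CC[C@]2(C)O)[C@H]1O[Si](C)(C)C(C)(C)C
F5 | step 18 | geometric isomer of 37 (ester on the C8 side) | CC(C)(C)[Si](C)(C)OC[C@@H]1CC[C@]2([C@H](CC=C)/C(=C(\C)C(=O)OC)CC[C@]2(C)O)[C@H]1O[Si](C)(C)C(C)(C)C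
F6 | step 11 | β-hydroxysilane from 23 (C10 epimers) | CC(C)(C)[Si](C)(C)OC[C@@H]1CC[C@]2(CC3(OCCO3)CCC2(O)C[Si](C)(C)C)[C@H]1O
F7 | step 11 | C10 exocyclic methylene homoallylic alcohol | CC(C)(C)[Si](C)(C)OC[C@@H]1CC[C@]2(CC3(OCCO3)CCC2=C)[C@H]1O
F8 | step 11 | C10 spiro-epoxide with oxygen on the C5 face | CC(C)(C)[Si](C)(C)OC[C@@H]1CC[C@]2(CC3(OCCO3)CC[C@]2(C4)O4)[C@H]1O
F9 | step 11 | C5,C10 diol (desilyl 25) | CC(C)(C)[Si](C)(C)OC[C@@H]1CC[C@]2(CC3(OCCO3)CC[C@]2(C)O)[C@H]1O
F10 | step 3 | cyclopent-2-en-1-one | O=C1C=CCC1
F11 | step 3 | (3R)-3-{[isopropoxy(dimethyl)silyl]methyl}cyclopent-1-en-1-yl trifluoromethanesulfonate | O=S(=O)(OC1=C[C@H](C[Si](C)(C)OC(C)C)CC1)C(F)(F)F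
F12 | step 3 | Negishi product bearing the silylmethyl group | ClCCCC1(OCCO1)CC2=C[C@H](C[Si](C)(C)OC(C)C)CC2
F13 | step 3 | [(1R)-3-{[2-(3-chloropropyl)-1,3-dioxolan-2-yl]methyl}cyclopent-2-en-1-yl]methanol | ClCCCC1(OCCO1)CC2=C[C@H](CO)CC2
A1 | alternative 1 | trans-6-allylcarvone | CC1=CC[C@H](C(C)=C)[C@@H](CC=C)C1=O
A2 | alternative 1 | 1-lithiocyclopropyl phenyl sulfide | [Li]C1(Sc2ccccc2)CC1
A3 | alternative 1 | spiro[3.5]nonenone with C6 allyl and C7 isopropenyl | CC1=CC[C@H](C(C)=C)[C@@H](CC=C)[C@]12CCC2=O
A4 | alternative 2 | methyl 2-(5-methylfuran-2-yl)propanoate | COC(=O)C(C)c1ccc(C)o1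
A5 | alternative 2 | α-substituted (5R)-menthyloxybutenolide | COC(=O)CCCC1=C[C@H](O[C@@H]2C[C@H](C)CC[C@H]2C(C)C)OC1=O
A6 | alternative 2 | exo oxanorbornene lactone | C[C@@]12C=C[C@](O1)(C(C)C(=O)OC)[C@H]3[C@H](O[C@@H]4C[C@H](C)CC[C@H]4C(C)C)OC(=O)[C@@]23CCCC(=O)OC
A7 | alternative 3 | C1-ethynyl spirocycle | C#C[C@@H]1CC[C@]2([C@H](CCCO)/C(=C(/C)C=O)CC[C@]2(C)O)[C@H]1O
A8 | alternative 3 | dienyl silyl ether with terminal alkene | C=C/C=C(\CO[Si](C)(C)C(C)(C)C)CCC=C(C)C
A9 | alternative 3 | target as its mono silyl ether | C=C(/C=C/C=C(\CO[Si](C)(C)C(C)(C)C)CCC=C(C)C)[C@@H]1CC[C@]2([C@H](CCCO)/C(=C(/C)C=O)CC[C@]2(C)O)[C@H]1O
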